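**Retrosynthetic overview**
1. Rings A/B with C5, C9 and C10 are bought in as (+)-manool (1); the furan that ends as the butenolide, with C16 and C21, is 3-acetyl-2-methylfuran (2).
2. C14=C15: methyl ketone 3 (from 1) and glyoxal 4 (from 2) are joined by aldol condensation to ene-dione 8.
3. Ring C: C8–C14 bond by 6-exo cyclisation of the C8 radical onto the ene-dione (8 to 9); this sets C8 and C14.
4. Ring D: C13=C21 bond by vinylogous aldol condensation of the furan 2-methyl group onto the C13 ketone (9 to 12); then carbinol 13 and acetate 14.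
5. Last and key step: oxidative dearomatisation of the furan of 14 (C–H oxygenation at C19, then tautomerisation with protonation at C13) gives the γ-ylidenebutenolide of 18 and sets C13. Ring order: A/B (chiral pool), C, D, butenolide.

Assumption and conventions: 1 and 2 are purchased; locants are labdane-type C1–C14 for rings A–C, then C15 (CH2 on C14), C16 (CH–O), C17/C18/C19/C20 (furan or butenolide carbons, ring O between C19 and C20) and C21 (carbon on C13); β is the face of the C10 methyl.

**Step 1**
Reactants: 1 (+)-manool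
Product: 3 14,15-dinorlabd-8(17)-en-13-one [4-((1S,4aS,8aS)-5,5,8a-trimethyl-2-methylidenedecahydronaphthalen-1-yl)butan-2-one]
Conditions: KMnO4, acetone–H2O, 0 °C
Reagents that add atoms: none
Why: Permanganate dihydroxylates the exposed monosubstituted vinyl group and cleaves the resulting glycol, so the tertiary carbinol carbon becomes the methyl ketone while the hindered 8(17)-methylene and C5, C9, C10 are untouched (oxidative cleavage of a tertiary allylic alcohol).

**Step 2**
Reactants: 2 3-acetyl-2-methylfuran
Product: 4 (2-methylfuran-3-yl)glyoxal [2-(2-methylfuran-3-yl)-2-oxoacetaldehyde], used anhydrous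
Conditions: SeO2, 1,4-dioxane–H2O, 90 °C; then toluene azeotrope
Reagents that add atoms: selenium dioxide, O=[Se]=O
Why: Riley oxidation of an aryl methyl ketone to the aryl glyoxal through its enol; the acetyl CH3 enolises far more readily than the furan 2-methyl group.

**Step 3**
Reactants: 3 14,15-dinorlabd-8(17)-en-13-one; 4 (2-methylfuran-3-yl)glyoxal
Product: 8 (E)-1-(2-methylfuran-3-yl)-6-[(1S,4aS,8aS)-5,5,8a-trimethyl-2-methylidenedecahydronaphthalen-1-yl]hex-2-ene-1,4-dione, via lithium enolate 5 (not isolated), via lithium aldolate 6 (not isolated), via mesylate 7 (not isolated)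
Conditions: LiN(i-Pr)2, THF, −78 °C; 4; then MsCl, Et3N, −78 → 0 °C
Reagents that add atoms: none
Why: Kinetic deprotonation gives the methyl-side enolate, which adds to the more electrophilic aldehyde carbonyl of 4 (crossed aldol), and mesylation followed by E1cB elimination gives the conjugated (E)-ene-dione, leaving no stereocentre at C15.

**Step 4**
Reactants: 8 (E)-ene-1,4-dione
Product: 9 tricyclic 1,4-diketone (rings A–C trans-anti-trans; C13 ketone; 8β-CH3; 14α-H with β-CH2C(=O)(2-methylfuran-3-yl) on C14)
Conditions: Fe(acac)3 (0.3 equiv), PhSiH3, EtOH–(CH2OH)2, 60 °C, 0.01 M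
Reagents that add atoms: none
Why: Hydrogen-atom transfer from an iron hydride to the 8(17)-methylene gives the tertiary C8 radical, which closes 6-exo onto the proximal ene-dione carbon (reductive MHAT Giese cyclisation) through a chair transition state with the new bond equatorial and anti to the C10 methyl, as in radical polyene cyclisations, so C8 carries a β-methyl; C14 forms with its side chain equatorial and is epimerisable next to the C13 ketone.

**Step 5**
Reactants: 9 tricyclic 1,4-diketone
Product: 12 tetracyclic furan dienone (16-oxo-13(21)-ene; ring D is a cyclohepta[b]furan-4-one fused to ring C at C13–C14; 14α-H), via potassium dienolate 10 (not isolated), via potassium aldolate 11 (not isolated)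
Conditions: KOt-Bu, t-BuOH–THF, 50 °C
Reagents that add atoms: none
Why: Proposed new method: the furan 2-methyl group is the γ-position of a vinylogous ester, so equilibrating alkoxide gives the extended dienolate (a dearomatised 2-methylene-2,3-dihydrofuran) that adds to the C13 ketone in a seven-membered aldol, and E1cB loss of hydroxide restores the furan and gives the conjugated C13=C21 alkene; this is the only irreversible exit because the C12, C14 and C15 enolates can form only three-membered or Bredt-blocked aldols; the closest known reactions are lateral condensations of 2-methyl-3-furoates and o-toluates and γ-deprotonation of vinylogous esters; the base also equilibrates C14 to the equatorial side chain (14α-H).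

**Step 6**
Reactants: 12 tetracyclic furan dienone
Product: 13 (16R)-16α-hydroxy fused furan (13(21)-ene)
Conditions: (S)-Me-CBS (20 mol%), BH3·SMe2, THF, −20 °C; MeOH
Reagents that add atoms: none
Why: Corey–Bakshi–Shibata reduction of an aryl alkyl ketone; the furan is the large group and CH2-15 the small one, so the (S)-oxazaborolidine delivers hydride to the face that gives the (R)-carbinol (16α-OH), as with 1-tetralone.

**Step 7**
Reactants: 13 (16R)-alcohol
Product: 14 (16R)-16α-acetoxy fused furan (13(21)-ene)
Conditions: Ac2O, pyridine, DMAP (cat.), CH2Cl2, 0 °C → rt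
Reagents that add atoms: acetic anhydride, CC(=O)OC(C)=O
Why: DMAP-catalysed O-acylation of the secondary alcohol with retention at C16 under basic, non-ionising conditions.

**Step 8**
Reactants: 14 (16R)-acetoxy fused furan
Product: 18 CNP0193439.1 [(16R)-16α-acetoxy γ-ylidenebutenolide; 5α-H, 8β-CH3, 9α-H, 10β-CH3, 13β-H, 14α-H], via furyl boronate 15 (not isolated), via boryloxyfuran 16 (not isolated), via furanol 17 (not isolated)
Conditions: [Ir(OMe)(cod)]2 (2 mol%), 4,4'-di-tert-butyl-2,2'-bipyridine (4 mol%), B2pin2, THF, 50 °C; then Me3NO, rt; then H2O, DBU (20 mol%), rt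
Reagents that add atoms: trimethylamine N-oxide, C[N+](C)(C)[O-]
Why: Proposed new method: iridium-catalysed C–H borylation takes the only furan α-C–H (C19) and N-oxide oxidation of the boronate gives the 2-hydroxyfuran, which is the aromatic trienol of the lactone; ketonisation at the remote alkene carbon C13 gives the fully conjugated γ-ylidenebutenolide as the most stable tautomer, and DBU keeps C13–H in equilibrium with the furanolate so that C13 settles in the trans C/D fusion (13β-H, C21 equatorial, away from the axial C8 methyl); the closest known reactions are oxidation of 2-furylboronates or 2-silyloxyfurans to butenolides and base isomerisation of γ-alkenyl butenolides to γ-ylidenebutenolides.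

**Compound list**
1 | (+)-manool, (13R)-labda-8(17),14-dien-13-ol | C=C[C@](C)(O)CC[C@H]1C(=C)CC[C@H]2C(C)(C)CCC[C@]12C | starting material
2 | 3-acetyl-2-methylfuran | Cc1occc1C(C)=O | starting material
3 | 14,15-dinorlabd-8(17)-en-13-one | CC(=O)CC[C@H]1C(=C)CC[C@H]2C(C)(C)CCC[C@]12C | intermediate
4 | (2-methylfuran-3-yl)glyoxal | Cc1occc1C(=O)C=O | intermediate
5 | lithium enolate of 3 (methyl side) | [Li]OC(=C)CC[C@H]1C(=C)CC[C@H]2C(C)(C)CCC[C@]12C | intermediate
6 | lithium aldolate (C15 epimers) | Cc1occc1C(=O)C(O[Li])CC(=O)CC[C@H]1C(=C)CC[C@H]2C(C)(C)CCC[C@]12C | intermediate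
7 | C15 mesylate (C15 epimers) | Cc1occc1C(=O)C(OS(C)(=O)=O)CC(=O)CC[C@H]1C(=C)CC[C@H]2C(C)(C)CCC[C@]12C | intermediate
8 | (E)-ene-1,4-dione | Cc1occc1C(=O)/C=C/C(=O)CC[C@H]1C(=C)CC[C@H]2C(C)(C)CCC[C@]12C | intermediate
9 | tricyclic 1,4-diketone (8β-CH3, 14α-H) | Cc1occc1C(=O)C[C@@H]2C(=O)CC[C@H]1[C@@]2(C)CC[C@H]2C(C)(C)CCC[C@]12C | intermediate
10 | potassium extended dienolate of 9 (2-methylene-2,3-dihydrofuran) | [K+].[O-]C(=C1C=COC1=C)C[C@@H]2C(=O)CC[C@H]1[C@@]2(C)CC[C@H]2C(C)(C)CCC[C@]12C | intermediate
11 | potassium aldolate, ring D closed (C13 configuration not controlled, removed on elimination) | O=C1C[C@@H]2C([O-])(Cc3occc31)CC[C@H]1[C@@]2(C)CC[C@H]2C(C)(C)CCC[C@]12C.[K+] | intermediate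
12 | tetracyclic furan dienone (16-oxo, 13(21)-ene) | O=C1C[C@@H]2C(=Cc3occc31)CC[C@H]1[C@@]2(C)CC[C@H]2C(C)(C)CCC[C@]12C | intermediate
13 | (16R)-16α-hydroxy fused furan | O[C@@H]1C[C@@H]2C(=Cc3occc31)CC[C@H]1[C@@]2(C)CC[C@H]2C(C)(C)CCC[C@]12C | intermediate
14 | (16R)-16α-acetoxy fused furan | CC(=O)O[C@@H]1C[C@@H]2C(=Cc3occc31)CC[C@H]1[C@@]2(C)CC[C@H]2C(C)(C)CCC[C@]12C | intermediate
15 | 19-(pinacolatoboryl)furan | CC(=O)O[C@@H]1C[C@@H]2C(=Cc3oc(B4OC(C)(C)C(C)(C)O4)cc31)CC[C@H]1[C@@]2(C)CC[C@H]2C(C)(C)CCC[C@]12C | intermediate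
16 | 19-(pinacolatoboryloxy)furan | CC(=O)O[C@@H]1C[C@@H]2C(=Cc3oc(OB4OC(C)(C)C(C)(C)O4)cc31)CC[C@H]1[C@@]2(C)CC[C@H]2C(C)(C)CCC[C@]12C | intermediate
17 | furan-19-ol | CC(=O)O[C@@H]1C[C@@H]2C(=Cc3oc(O)cc31)CC[C@H]1[C@@]2(C)CC[C@H]2C(C)(C)CCC[C@]12C | intermediate
18 | CNP0193439.1 | CC(=O)O[C@@H]1C[C@@H]2[C@@H](C=C3OC(=O)C=C31)CC[C@H]1[C@@]2(C)CC[C@H]2C(C)(C)CCC[C@]12C | target

**Totals and risks**
Total steps: 8. Longest linear sequence: 7 (steps 1, 3, 4, 5, 6, 7, 8 from 1).

Step 8 is the most likely to fail, either in the tautomerisation or in the equilibration at C13. The fallback sets out from 13 and comes back at 18, fixing C13 by reduction before the furan is oxidised. Li, NH3–THF, t-BuOH, −78 °C reduces the furan-conjugated alkene to the 13β-H saturated fused furan alcohol F1; as in dissolving-metal reductions of enones and styrenes, protonation of the distal carbon gives the more stable trans fusion. Ac2O and pyridine give the saturated furan acetate F2. Rose bengal, O2, light and i-Pr2NEt in CH2Cl2 at −78 °C (singlet-oxygen [4+2], then Kornblum–DeLaMare opening) give the γ-hydroxybutenolide F3. Ac2O and pyridine at 60 °C dehydrate it to 18.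

Step 5 is next, since the lateral deprotonation may be too slow. The fallback sets out from 9 and comes back at 12, making the C13=C21 bond by an olefination instead. NBS and AIBN in PhCF3 at 80 °C brominate the furan methyl group to the bromomethyl diketone F4. PPh3 in toluene gives the phosphonium bromide F5. K2CO3 and 18-crown-6 in toluene at 80 °C form the acyl-stabilised ylide, which closes ring D by intramolecular Wittig reaction on the C13 ketone to give 12.

Step 4 is third; the ene-dione may be reduced, or the B/C fusion may come out cis. The fallback sets out from 3 and comes back at 9, closing ring C by a cationic instead of a radical cyclisation. NaH and (MeO)2CO in refluxing THF give the β-keto ester F6. SnCl4 in CH2Cl2 at 0 °C lets the keto ester enol trap the C8 cation in a chair transition state, giving the trans-anti-trans tricyclic β-keto ester F7. K2CO3 in acetone with 3-(bromoacetyl)-2-methylfuran F8 (from 2 with CuBr2 in refluxing EtOAc) alkylates C14 to the alkylated keto ester F9. LiCl in wet DMSO at 150 °C (Krapcho) removes the ester and gives 9 with the equatorial side chain.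

**Further compounds**
F1 | step 8 | (16R)-16α-hydroxy-13β-H saturated fused furan | O[C@@H]1C[C@@H]2[C@@H](Cc3occc31)CC[C@H]1[C@@]2(C)CC[C@H]2C(C)(C)CCC[C@]12C
F2 | step 8 | (16R)-16α-acetoxy-13β-H saturated fused furan | CC(=O)O[C@@H]1C[C@@H]2[C@@H](Cc3occc31)CC[C@H]1[C@@]2(C)CC[C@H]2C(C)(C)CCC[C@]12C
F3 | step 8 | γ-hydroxybutenolide (20-hydroxy, C20 epimers) | CC(=O)O[C@@H]1C[C@@H]2[C@@H](CC3(O)OC(=O)C=C31)CC[C@H]1[C@@]2(C)CC[C@H]2C(C)(C)CCC[C@]12C
F4 | step 5 | bromomethyl diketone (2-bromomethylfuran analogue of 9) | BrCc1occc1C(=O)C[C@@H]2C(=O)CC[C@H]1[C@@]2(C)CC[C@H]2C(C)(C)CCC[C@]12C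
F5 | step 5 | phosphonium bromide | [Br-].O=C(C[C@@H]2C(=O)CC[C@H]1[C@@]2(C)CC[C@H]2C(C)(C)CCC[C@]12C)c1ccoc1C[P+](c1ccccc1)(c1ccccc1)c1ccccc1
F6 | step 4 | β-keto ester, methyl 3-oxo-5-[(1S,4aS,8aS)-5,5,8a-trimethyl-2-methylidenedecahydronaphthalen-1-yl]pentanoate | COC(=O)CC(=O)CC[C@H]1C(=C)CC[C@H]2C(C)(C)CCC[C@]12C
F7 | step 4 | tricyclic β-keto ester (13-oxo, 14β-CO2CH3, 8β-CH3) | COC(=O)[C@@H]2C(=O)CC[C@H]1[C@@]2(C)CC[C@H]2C(C)(C)CCC[C@]12C
F8 | step 4 | 3-(bromoacetyl)-2-methylfuran | Cc1occc1C(=O)CBr
F9 | step 4 | C14-alkylated keto ester (C14 configuration immaterial) | COC(=O)C2(CC(=O)c3ccoc3C)C(=O)CC[C@H]1[C@@]2(C)CC[C@H]2C(C)(C)CCC[C@]12C
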